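**Plan**

- Oxolane numbering: O1, C2 (guaiacyl), C3 (carries C9H2–O-stearoyl), C4 (carries C7'H2–aryl), C5. After removal of two phenol silyl groups, the retrosynthesis cuts C3–C4 and C7'–aryl in one operation.
- Enabling feature: when O1 carries an allyl group (C5–C4=C7'), a radical at C3 is placed for 5-exo attack on C4. This closes ring O1–C2–C3–C4–C5 and moves the radical to C7', the carbon that must bond to the second guaiacyl ring.
- Further cuts: C3–I back to C3–OH; C9–O(stearate) and O1–C5 back to an epoxy alcohol; the epoxide oxygen back to an aryl vinyl carbinol; C2–C3 back to vanillin plus a vinyl nucleophile.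
- Forward: the acyclic C2–C3–C9 chain is built and functionalised (steps 1–6), the aryl bromide is silylated (step 7), the only ring and the benzyl–aryl bond arise together (step 8), and desilylation ends the route (step 9).
- Stereochemistry: C2 comes from a Sharpless kinetic-resolution epoxidation with D-(−)-diisopropyl tartrate. C3 and C4 are set relative to C2 in the radical ring closure (2,3-trans, 3,4-cis); the C3 configuration of the acyclic intermediates is erased there.

Key step: step 8

Remark on the chemistry: the phenols are carried as triisopropylsilyl ethers because the aryl O–Si bond must survive an alkoxide (step 4) and a hot carboxylate medium (step 5); the (S)-carbinol is taken to be the fast-reacting enantiomer with D-(−)-tartrate, as follows from the usual facial rule once aryl outranks vinyl.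

**Route**

Step 1
Reactants: 1 vanillin; 2 chlorotriisopropylsilane
Product: 3 3-methoxy-4-(triisopropylsilyloxy)benzaldehyde
Conditions: iPr3SiCl (1.1 equiv), imidazole (2 equiv), DMF, 0 °C to rt
Reagents that add atoms: chlorotriisopropylsilane (2), CC(C)[Si](Cl)(C(C)C)C(C)C
Why: Silylation of a phenol with a silyl chloride and imidazole is routine, and the bulky triisopropylsilyl ether tolerates the organometallic, basic and reducing steps that follow.

Step 2
Reactants: 3 3-methoxy-4-(triisopropylsilyloxy)benzaldehyde; 4 vinylmagnesium bromide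
Product: 6 racemic 1-[3-methoxy-4-(triisopropylsilyloxy)phenyl]prop-2-en-1-ol, via bromomagnesium alkoxide 5 (not isolated)
Conditions: CH2=CHMgBr (1.2 equiv), THF, −78 to 0 °C; then aq NH4Cl
Reagents that add atoms: vinylmagnesium bromide (4), C=C[Mg]Br
Why: Grignard 1,2-addition to an aromatic aldehyde forms the C2–C3 bond; the carbinol centre (future C2) is formed racemic and is resolved in step 3.

Step 3
Reactants: 6 racemic 1-[3-methoxy-4-(triisopropylsilyloxy)phenyl]prop-2-en-1-ol; 7 tert-butyl hydroperoxide
Product: 8 (R)-[3-methoxy-4-(triisopropylsilyloxy)phenyl][(2S)-oxiran-2-yl]methanol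
Conditions: Ti(OiPr)4 (0.1 equiv), D-(−)-diisopropyl tartrate (0.15 equiv), tBuOOH (0.45 equiv), 4 Å MS, CH2Cl2, −20 °C, run to about 45% conversion
Reagents that add atoms: tert-butyl hydroperoxide (7), CC(C)(C)OO
Why: Sharpless kinetic-resolution epoxidation of a secondary allylic alcohol: with D-(−)-tartrate the (S)-carbinol should react fast and take oxygen on the alkene face that gives the erythro epoxy alcohol, which fixes future C2 (now R by priority change) and the oxirane carbon (S), while the (R)-enantiomer of 6 stays behind and is removed by chromatography.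

Step 4
Reactants: 8 (R)-[3-methoxy-4-(triisopropylsilyloxy)phenyl][(2S)-oxiran-2-yl]methanol; 9 allyl bromide
Product: 11 (2S)-2-{(R)-(allyloxy)[3-methoxy-4-(triisopropylsilyloxy)phenyl]methyl}oxirane, via sodium alkoxide 10 (not isolated)
Conditions: NaH (1.1 equiv), THF, 0 °C; then allyl bromide (1.5 equiv), Bu4NI (5 mol %), 0 °C to rt
Reagents that add atoms: allyl bromide (9), C=CCBr
Why: Williamson etherification forms O1–C5; alkylation of the alkoxide by the reactive allyl halide in an aprotic solvent at low temperature should outrun Payne rearrangement, and no bond to a stereocentre is broken.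

Step 5
Reactants: 11 (2S)-2-{(R)-(allyloxy)[3-methoxy-4-(triisopropylsilyloxy)phenyl]methyl}oxirane; 12 stearic acid
Product: 13 (2S,3R)-3-(allyloxy)-2-hydroxy-3-[3-methoxy-4-(triisopropylsilyloxy)phenyl]propyl octadecanoate
Conditions: stearic acid (1.2 equiv), Bu4NBr (10 mol %), toluene, 90 °C
Reagents that add atoms: stearic acid (12), CCCCCCCCCCCCCCCCCC(=O)O
Why: Ammonium-carboxylate-catalysed SN2 opening of a terminal epoxide by a carboxylic acid occurs at the unhindered CH2 (future C9), installs the ester without touching either stereocentre, and the weakly acidic medium disfavours acyl migration and spares the aryl silyl ether.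

Step 6
Reactants: 13 (2S,3R)-3-(allyloxy)-2-hydroxy-3-[3-methoxy-4-(triisopropylsilyloxy)phenyl]propyl octadecanoate; 14 iodine
Product: 15 (2R,3R)-3-(allyloxy)-2-iodo-3-[3-methoxy-4-(triisopropylsilyloxy)phenyl]propyl octadecanoate
Conditions: PPh3 (1.5 equiv), I2 (1.5 equiv), imidazole (3 equiv), toluene, 60 °C
Reagents that add atoms: iodine (14), II
Why: Appel iodination under Garegg–Samuelsson conditions: iodide displaces the alkoxyphosphonium group with inversion at future C3, a configuration of no consequence because this carbon becomes a planar radical in step 8.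

Step 7
Reactants: 16 4-bromo-2-methoxyphenol; 2 chlorotriisopropylsilane
Product: 17 (4-bromo-2-methoxyphenoxy)triisopropylsilane
Conditions: iPr3SiCl (1.1 equiv), imidazole (2 equiv), DMF, rt
Reagents that add atoms: chlorotriisopropylsilane (2), CC(C)[Si](Cl)(C(C)C)C(C)C
Why: Routine phenol silylation gives the aryl bromide partner with the same protecting group as the other ring, so that one operation frees both phenols at the end.

Step 8
Reactants: 15 (2R,3R)-3-(allyloxy)-2-iodo-3-[3-methoxy-4-(triisopropylsilyloxy)phenyl]propyl octadecanoate; 17 (4-bromo-2-methoxyphenoxy)triisopropylsilane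
Product: 18 [(2S,3R,4R)-4-[3-methoxy-4-(triisopropylsilyloxy)benzyl]-2-[3-methoxy-4-(triisopropylsilyloxy)phenyl]oxolan-3-yl]methyl octadecanoate
Conditions: NiBr2(dme) (10 mol %), 4,4'-di-tert-butyl-2,2'-bipyridine (12 mol %), Zn powder (2 equiv), 17 (1.5 equiv), DMA, 25 °C, 15 added over 2 h
Reagents that add atoms: (4-bromo-2-methoxyphenoxy)triisopropylsilane (17), Brc1ccc(O[Si](C(C)C)(C(C)C)C(C)C)c(OC)c1
Why: Halogen-atom abstraction from 15 by a reduced nickel–bipyridine species should release a secondary radical at C3; this radical adds to C4 of the O-allyl group, the C7' radical that results is intercepted by the aryl–nickel bromide complex (divalent nickel) that 17 forms with zerovalent nickel, the trivalent nickel intermediate collapses by C7'–aryl reductive elimination, and zinc regenerates the low-valent catalyst. The nearest established reaction type is the nickel-catalysed reductive 1,2-dicarbofunctionalisation of alkenes, in which an alkyl halide tethered to the alkene cyclises as a radical and the cyclised radical is cross-coupled with an aryl halide. The oxolane ring (O1–C2–C3–C4–C5) closes in the 5-exo-trig mode through formation of C3–C4. C3 and C4 are new stereocentres controlled by the existing C2 centre: in the chair-like transition state the C2 aryl group lies pseudo-equatorial, the C9 arm on the radical carbon turns away from it (2,3-trans) and ends cis to the nascent C7' arm (3,4-cis), whichever configuration the iodide carbon had. The step needs ring closure to precede arylation and needs 2,3-trans/3,4-cis diastereoselection; the first is secured by the high unimolecular rate of a 3-oxa-5-hexenyl radical against bimolecular capture by a catalyst kept at low concentration, the second by the bulky aryl group directly beside the radical centre. The ester, the ether and the aryl silyl ethers are spectators under these mild reducing conditions.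

Step 9
Reactants: 18 [(2S,3R,4R)-4-[3-methoxy-4-(triisopropylsilyloxy)benzyl]-2-[3-methoxy-4-(triisopropylsilyloxy)phenyl]oxolan-3-yl]methyl octadecanoate
Product: 19 [(2S,3R,4R)-4-(4-hydroxy-3-methoxybenzyl)-2-(4-hydroxy-3-methoxyphenyl)oxolan-3-yl]methyl octadecanoate (target)
Conditions: Bu4NF (2.4 equiv), AcOH (2.4 equiv), THF, 0 °C
Reagents that add atoms: none
Why: Fluoride cleaves aryl silyl ethers quickly, and buffering with acetic acid keeps the primary stearate and the benzylic ether centre at C2 away from basic phenoxide conditions, so no stereocentre is touched.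

**Compound list**

1 | vanillin | O=Cc1ccc(O)c(OC)c1 | starting material
2 | chlorotriisopropylsilane | CC(C)[Si](Cl)(C(C)C)C(C)C | starting material
3 | 3-methoxy-4-(triisopropylsilyloxy)benzaldehyde | O=Cc1ccc(O[Si](C(C)C)(C(C)C)C(C)C)c(OC)c1 | intermediate
4 | vinylmagnesium bromide | C=C[Mg]Br | starting material
5 | bromomagnesium alkoxide of 6 (racemic, not isolated) | C=CC(O[Mg]Br)c1ccc(O[Si](C(C)C)(C(C)C)C(C)C)c(OC)c1 | intermediate
6 | racemic 1-[3-methoxy-4-(triisopropylsilyloxy)phenyl]prop-2-en-1-ol | C=CC(O)c1ccc(O[Si](C(C)C)(C(C)C)C(C)C)c(OC)c1 | intermediate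
7 | tert-butyl hydroperoxide | CC(C)(C)OO | starting material
8 | (R)-[3-methoxy-4-(triisopropylsilyloxy)phenyl][(2S)-oxiran-2-yl]methanol | O[C@H](c1ccc(O[Si](C(C)C)(C(C)C)C(C)C)c(OC)c1)[C@@H]1CO1 | intermediate
9 | allyl bromide | C=CCBr | starting material
10 | sodium alkoxide of 8 (not isolated) | [Na+].[O-][C@H](c1ccc(O[Si](C(C)C)(C(C)C)C(C)C)c(OC)c1)[C@@H]1CO1 | intermediate
11 | (2S)-2-{(R)-(allyloxy)[3-methoxy-4-(triisopropylsilyloxy)phenyl]methyl}oxirane | C=CCO[C@H](c1ccc(O[Si](C(C)C)(C(C)C)C(C)C)c(OC)c1)[C@@H]1CO1 | intermediate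
12 | stearic acid | CCCCCCCCCCCCCCCCCC(=O)O | starting material
13 | (2S,3R)-3-(allyloxy)-2-hydroxy-3-[3-methoxy-4-(triisopropylsilyloxy)phenyl]propyl octadecanoate | CCCCCCCCCCCCCCCCCC(=O)OC[C@H](O)[C@H](OCC=C)c1ccc(O[Si](C(C)C)(C(C)C)C(C)C)c(OC)c1 | intermediate
14 | iodine | II | starting material
15 | (2R,3R)-3-(allyloxy)-2-iodo-3-[3-methoxy-4-(triisopropylsilyloxy)phenyl]propyl octadecanoate | CCCCCCCCCCCCCCCCCC(=O)OC[C@@H](I)[C@H](OCC=C)c1ccc(O[Si](C(C)C)(C(C)C)C(C)C)c(OC)c1 | intermediate
16 | 4-bromo-2-methoxyphenol | Oc1ccc(Br)cc1OC | starting material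
17 | (4-bromo-2-methoxyphenoxy)triisopropylsilane | Brc1ccc(O[Si](C(C)C)(C(C)C)C(C)C)c(OC)c1 | intermediate
18 | [(2S,3R,4R)-4-[3-methoxy-4-(triisopropylsilyloxy)benzyl]-2-[3-methoxy-4-(triisopropylsilyloxy)phenyl]oxolan-3-yl]methyl octadecanoate | CCCCCCCCCCCCCCCCCC(=O)OC[C@H]1[C@@H](Cc2ccc(O[Si](C(C)C)(C(C)C)C(C)C)c(OC)c2)CO[C@@H]1c1ccc(O[Si](C(C)C)(C(C)C)C(C)C)c(OC)c1 | intermediate
19 | [(2S,3R,4R)-4-(4-hydroxy-3-methoxybenzyl)-2-(4-hydroxy-3-methoxyphenyl)oxolan-3-yl]methyl octadecanoate | CCCCCCCCCCCCCCCCCC(=O)OC[C@H]1[C@@H](Cc2ccc(O)c(OC)c2)CO[C@@H]1c1ccc(O)c(OC)c1 | target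

**Step count**

Total steps: 9. Longest linear sequence: 8 (steps 1–6, 8 and 9; step 7 is a one-step side branch).

**Steps most likely to fail** (Ar = 3-methoxy-4-(triisopropylsilyloxy)phenyl)

Step 8. Three things may go wrong:
- the C3 centre may be reduced to an organozinc or organonickel species before the ring closes, which then expels the neighbouring stearate or allyloxy group (Boord-type elimination);
- C3 may be arylated directly without cyclisation;
- the chair preference may be too weak for clean 3,4-cis selectivity.

Fallback: the two bonds are made in separate operations. Setting out from 15, iodine-atom-transfer radical cyclisation (Et3B, trace air, benzene, rt) should give [(2S,3R,4R)-4-(iodomethyl)-2-Ar-oxolan-3-yl]methyl octadecanoate F1 with no reducing metal present. F1 is a primary iodide without a leaving group on the neighbouring carbon. It is then joined to 17 by nickel-catalysed cross-electrophile coupling (NiBr2(dme), 4,4'-di-tert-butyl-2,2'-bipyridine, Zn, DMA, rt), which comes back to the route at 18.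

Step 6. The stearate carbonyl may participate in the alkoxyphosphonium ion (acyloxonium formation, then iodide attack at C9 with acyl shift), or E2 elimination may win at this hindered secondary carbon flanked by two oxygenated carbons.

Fallback: the iodide is introduced while C9 carries a non-participating silyl ether, and the ester is attached afterwards.
- Setting out from 11, the epoxide is hydrolysed with water and racemic (salen)Co(OAc) [salen = N,N'-bis(3,5-di-tert-butylsalicylidene)cyclohexane-1,2-diamine dianion] in THF to the diol (2S,3R)-3-(allyloxy)-3-Ar-propane-1,2-diol F2.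
- tBuMe2SiCl and imidazole in CH2Cl2 at 0 °C silylate the primary hydroxyl to give (2S,3R)-3-(allyloxy)-1-(tert-butyldimethylsilyloxy)-3-Ar-propan-2-ol F3.
- PPh3, I2 and imidazole convert F3 with inversion into the iodide {[(2R,3R)-3-(allyloxy)-2-iodo-3-Ar-propyl]oxy}(tert-butyl)dimethylsilane F4.
- HF·pyridine in THF–pyridine at 0 °C removes the alkyl silyl ether in the presence of the aryl one to give the iodo alcohol (2R,3R)-3-(allyloxy)-2-iodo-3-Ar-propan-1-ol F5.
- Stearoyl chloride and pyridine in CH2Cl2 at 0 °C acylate F5, which comes back to the route at 15.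

Step 3. The rate difference between the enantiomers of this terminal-vinyl carbinol may be too small to give enantiopure epoxy alcohol at useful conversion, and the Lewis-acidic titanium may ionise the electron-rich benzylic carbinol.

Fallback: resolution and epoxidation are separated. Setting out from 6, acylation with vinyl acetate over immobilised Candida antarctica lipase B (tert-butyl methyl ether, rt) should convert the (R)-enantiomer into (R)-1-Ar-prop-2-en-1-yl acetate F7 and leave (S)-1-Ar-prop-2-en-1-ol F6. After separation, F6 is epoxidised to full conversion with Ti(OiPr)4, D-(−)-diisopropyl tartrate and tBuOOH (matched pair, CH2Cl2, −20 °C). The titanium reagent then only has to control the alkene face, and the sequence comes back to the route at 8.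

**Further compounds**

F1 | step 8 | [(2S,3R,4R)-4-(iodomethyl)-2-[3-methoxy-4-(triisopropylsilyloxy)phenyl]oxolan-3-yl]methyl octadecanoate | CCCCCCCCCCCCCCCCCC(=O)OC[C@H]1[C@@H](CI)CO[C@@H]1c1ccc(O[Si](C(C)C)(C(C)C)C(C)C)c(OC)c1
F2 | step 6 | (2S,3R)-3-(allyloxy)-3-[3-methoxy-4-(triisopropylsilyloxy)phenyl]propane-1,2-diol | OC[C@H](O)[C@H](OCC=C)c1ccc(O[Si](C(C)C)(C(C)C)C(C)C)c(OC)c1
F3 | step 6 | (2S,3R)-3-(allyloxy)-1-(tert-butyldimethylsilyloxy)-3-[3-methoxy-4-(triisopropylsilyloxy)phenyl]propan-2-ol | CC(C)(C)[Si](C)(C)OC[C@H](O)[C@H](OCC=C)c1ccc(O[Si](C(C)C)(C(C)C)C(C)C)c(OC)c1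
F4 | step 6 | {[(2R,3R)-3-(allyloxy)-2-iodo-3-[3-methoxy-4-(triisopropylsilyloxy)phenyl]propyl]oxy}(tert-butyl)dimethylsilane | CC(C)(C)[Si](C)(C)OC[C@@H](I)[C@H](OCC=C)c1ccc(O[Si](C(C)C)(C(C)C)C(C)C)c(OC)c1
F5 | step 6 | (2R,3R)-3-(allyloxy)-2-iodo-3-[3-methoxy-4-(triisopropylsilyloxy)phenyl]propan-1-ol | OC[C@@H](I)[C@H](OCC=C)c1ccc(O[Si](C(C)C)(C(C)C)C(C)C)c(OC)c1
F6 | step 3 | (S)-1-[3-methoxy-4-(triisopropylsilyloxy)phenyl]prop-2-en-1-ol | C=C[C@H](O)c1ccc(O[Si](C(C)C)(C(C)C)C(C)C)c(OC)c1
F7 | step 3 | (R)-1-[3-methoxy-4-(triisopropylsilyloxy)phenyl]prop-2-en-1-yl acetate | C=C[C@@H](OC(C)=O)c1ccc(O[Si](C(C)C)(C(C)C)C(C)C)c(OC)c1
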